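**Retrosynthetic overview**
1. Cespitularin K ⇐ acetylation and Peterson unmasking of C4=C20 ⇐ tricycle 22 ⇐ key disconnection C11–C15: ring A is closed last, on the 13-membered seco-A macrocycle 21, by a cobalt-hydride radical cycloisomerisation that also turns the 13-membered ring into ring B.
2. Enabling feature: in ring C the C11=C12 bond lies between the C10 and C18 carbonyls (cyclopent-4-ene-1,3-dione), and its unsubstituted end C11 sits 1,6 to C15 of an isopropenyl group on C1. The tertiary C15 radical can therefore add 6-endo, and loss of the C11 hydrogen returns the same enedione. C9–H, between the two carbonyls, is epimerisable.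
3. Ring C of 21 ⇐ ylidenebutenolide 19 (methoxide rearrangement, C9–C10); 13-membered ring ⇐ intramolecular vinylogous Mukaiyama reaction (C9–C18); C5–C6 ⇐ boron aldol; C12–C13 ⇐ Negishi coupling.
4. Stereochemistry: C1 is bought with (+)-limonene oxide, C6 is set by reagent control, C9 is relayed from C1 in the key step; the C4 epimers and ylidene isomers are erased later.
5. Order of ring formation: butenolide (bought) → 13-membered carbocycle (step 11) → ring C (step 12) → ring A and ring B (step 13).

Key step: step 13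

Remark on numbering: verticillane locants are used. C1 = ring-A methine; C2, C3 = CH2; C4 = C(=C20H2); C5 = CH2; C6 = CH–OAc; C7=C8 (C8 carries methyl C19); C9 = CH between the ketones; C10 = ketone carbon on C11; C11=C12 = ring-fusion alkene (C11 carries C15); C13, C14 = ring-A CH2; C15 = CMe2; C18 = ketone carbon between C12 and C9. Ring A = C1/C14/C13/C12/C11/C15; ring B = the 12-membered ring C1–C11 plus C15; ring C = C9/C10/C11/C12/C18.

Assumption: the diisopinocampheylboron enolate of a methyl ketone made from (+)-Ipc2BCl is taken to add to the Si face of the aldehyde (6S); should the sense be the opposite, the enantiomeric reagent is used in step 8 with no other change.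

**Route**

Step 1
Reactants: 1 (+)-limonene 1,2-oxide [(4R), cis/trans mixture]
Product: 3 (3R)-6-oxo-3-(prop-1-en-2-yl)heptanal, via glycol 2 (not isolated)
Conditions: H5IO6, THF/H2O, 0 to 23 °C
Reagents that add atoms: water, O
Why: Periodic acid should hydrolyse the epoxide to the 1,2-diol and cleave it in the same flask (Malaprade glycol cleavage); the stereocentre that becomes C1 is not touched.

Step 2
Reactants: 3 (3R)-6-oxo-3-(prop-1-en-2-yl)heptanal
Product: 4 (5R)-7-hydroxy-5-(prop-1-en-2-yl)heptan-2-one
Conditions: NaBH4 (0.3 equiv), EtOH/CH2Cl2, −78 °C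
Reagents that add atoms: none
Why: At low temperature borohydride reduces the aldehyde much faster than the methyl ketone (chemoselective hydride reduction).

Step 3
Reactants: 4 (5R)-7-hydroxy-5-(prop-1-en-2-yl)heptan-2-one
Product: 5 (5R)-7-iodo-5-(prop-1-en-2-yl)heptan-2-one
Conditions: PPh3, I2, imidazole, CH2Cl2, 0 °C
Reagents that add atoms: iodine, II
Why: Appel-type iodination of a primary alcohol, to which the ketone and the alkene are inert.

Step 4
Reactants: 5 (5R)-7-iodo-5-(prop-1-en-2-yl)heptan-2-one; 6 4-bromofuran-2(5H)-one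
Product: 8 4-[(3S)-6-oxo-3-(prop-1-en-2-yl)heptyl]furan-2(5H)-one, via alkylzinc iodide 7 (not isolated)
Conditions: Zn dust, LiCl, THF, 40 °C; then 6, Pd(OAc)2, SPhos, THF, 23 °C
Reagents that add atoms: none
Why: Zinc insertion into the primary iodide tolerates the methyl ketone, and Negishi coupling with the β-bromo enoate forms C12–C13 (the descriptor at C1 changes only by the priority rules).

Step 5
Reactants: 9 1,1-dimethoxypropan-2-one; 10 triethyl phosphonoacetate
Product: 11 ethyl (E)-4,4-dimethoxy-3-methylbut-2-enoate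
Conditions: NaH, THF, 0 to 23 °C
Reagents that add atoms: none
Why: Horner–Wadsworth–Emmons olefination of the activated ketone should favour the E enoate (ester trans to the acetal carbon); the minor Z isomer is removed by chromatography.

Step 6
Reactants: 11 ethyl (E)-4,4-dimethoxy-3-methylbut-2-enoate
Product: 12 (E)-4,4-dimethoxy-3-methylbut-2-en-1-ol
Conditions: i-Bu2AlH (2.2 equiv), CH2Cl2, −78 °C; Rochelle salt
Reagents that add atoms: none
Why: 1,2-Reduction of the conjugated ester with an aluminium hydride leaves the acetal and the alkene geometry intact.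

Step 7
Reactants: 12 (E)-4,4-dimethoxy-3-methylbut-2-en-1-ol
Product: 13 (E)-4,4-dimethoxy-3-methylbut-2-enal
Conditions: MnO2, CH2Cl2, 23 °C
Reagents that add atoms: none
Why: Allylic oxidation with MnO2 is neutral and keeps the acetal and the E geometry.

Step 8
Reactants: 8 4-[(3S)-6-oxo-3-(prop-1-en-2-yl)heptyl]furan-2(5H)-one; 13 (E)-4,4-dimethoxy-3-methylbut-2-enal
Product: 15 4-[(3S,8S,9E)-8-hydroxy-11,11-dimethoxy-10-methyl-6-oxo-3-(prop-1-en-2-yl)undec-9-en-1-yl]furan-2(5H)-one, via boron enolate 14 (not isolated)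
Conditions: (+)-Ipc2BCl, Et3N, Et2O, −78 to 0 °C; then 13, −78 to −20 °C; H2O2, pH 7 buffer, MeOH, 0 °C
Reagents that add atoms: none
Why: In this diisopinocampheylboron aldol reaction the amine/chloroborane pair should enolise only the methyl ketone on its methyl side, and the reagent sets C6 (S) through the boat transition state, independent of the remote C1; the minor C6 epimer is a diastereomer and is separated.

Step 9
Reactants: 15 the aldol of step 8
Product: 16 4-[(3S,8S,9E)-6,8-dihydroxy-11,11-dimethoxy-10-methyl-3-(prop-1-en-2-yl)-6-[(trimethylsilyl)methyl]undec-9-en-1-yl]furan-2(5H)-one (both C4 epimers)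
Conditions: Me3SiCH2MgCl (3.5 equiv), CeCl3 (3.5 equiv), THF, −78 to 0 °C
Reagents that add atoms: (trimethylsilyl)methylmagnesium chloride, C[Si](C)(C)C[Mg]Cl
Why: The weakly basic organocerium reagent should add 1,2 to the ketone faster than to the butenolide (first half of a Peterson olefination), so C4=C20 is stored as a β-hydroxysilane; the new C4 centre is a mixture that is erased in step 14.

Step 10
Reactants: 16 the diol of step 9
Product: 17 tris-silyl compound: the 2-(tert-butyldimethylsilyloxy)furan of 16 with the C4 and C6 hydroxyls as tert-butyldimethylsilyl ethers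
Conditions: t-BuMe2SiOTf (3.5 equiv), Et3N (5 equiv), CH2Cl2, −78 to 0 °C
Reagents that add atoms: tert-butyldimethylsilyl trifluoromethanesulfonate, CC(C)(C)[Si](C)(C)OS(=O)(=O)C(F)(F)F
Why: The silyl triflate/amine pair silylates both alcohols and converts the butenolide into its aromatic 2-silyloxyfuran (soft enolisation), the nucleophile for ring closure.

Step 11
Reactants: 17 the tris-silyl compound of step 10
Product: 19 13-membered (Z)-ylidenebutenolide: butenolide (O, C10, C11, C12, C18) with exocyclic C18=C9; C9 is joined through C8(Me)=C7 (E), C6 (S, silyl ether), C5, C4 (silyl ether, CH2SiMe3), C3, C2, C1 (isopropenyl, configuration from limonene), C14 and C13 back to C12, via methoxy adduct 18 (not isolated)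
Conditions: Me3SiOTf (0.2 equiv), CH2Cl2, −78 °C, syringe-pump addition of 17 (1 mM); then DBU, −78 to 23 °C
Reagents that add atoms: none
Why: The silyl triflate ionises the allylic acetal, the silyloxyfuran attacks the oxocarbenium ion through its γ-carbon C18 (intramolecular vinylogous Mukaiyama reaction), and DBU eliminates methanol (E1cB); the C9/C18 centres of 18 and any E isomer of the ylidene are erased in step 12.

Step 12
Reactants: 19 the macrocyclic ylidenebutenolide
Product: 21 seco-A enedione: cyclopent-4-ene-1,3-dione (C9, C10, C11, C12, C18; C11 carries H) bridged from C9 to C12 by the ten-carbon chain C8 to C13 (13-membered ring; C9 epimers; C1 and C6 as in 19), via keto ester 20 (not isolated)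
Conditions: NaOMe (2 equiv), MeOH/THF, 0 to 23 °C; then AcOH
Reagents that add atoms: none
Why: In the ylidenebutenolide-to-cyclopentenedione rearrangement, methoxide opens the enol lactone to the (Z)-4-oxo-enoate and the doubly activated C9 closes onto the C10 ester (Dieckmann condensation); the product is held as its enolate until the quench.

Step 13
Reactants: 21 the seco-A enedione
Product: 22 tricycle: rings A, B and C of the target with C4 as C(OSiMe2t-Bu)(CH2SiMe3) and C6 as its tert-butyldimethylsilyl ether (C6 S, C9 S, C1 as in the target)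
Conditions: Co(salen)Cl (5 mol%; salen = N,N'-bis(3,5-di-tert-butylsalicylidene)cyclohexane-1,2-diaminate), PhSiH3 (10 mol%), benzene, 23 °C, argon; then Et3N (0.2 equiv), 23 °C
Reagents that add atoms: none
Why: Proposed new method: a cobalt hydride formed from Co(salen)Cl and PhSiH3 should transfer a hydrogen atom to the terminal carbon C16 of the isopropenyl group, and the tertiary C15 radical should add to C11 to give a tertiary C12 radical stabilised by the C18 carbonyl; divalent cobalt then takes the hydrogen atom from C11 (or from C13, after which the exocyclic enone tautomerises to the same enedione), which returns the hydride and makes the reaction a catalytic, redox-neutral isomerisation with no stoichiometric reductant that could reduce the enedione. The closest known reaction types are the Co(salen)-catalysed hydrogen-atom-transfer cycloisomerisation of dienes and the hydrogen-atom-transfer-initiated 6-endo Giese cyclisation onto cyclic enones tethered at the α-carbon; new here is the cyclopent-4-ene-1,3-dione as acceptor. Ring A is closed in the 6-endo-trig mode, and because the C11–C15 bond is common to rings A and B, the same bond turns the 13-membered carbocycle of 21 into the 12-membered ring B. No stereocentre is formed at C15 or C11, and C1 is carried from limonene because a radical, unlike the cation of the biosynthetic ring closure, cannot scramble it by a 1,2-hydride shift; C9 epimerises under the Et3N finish to the one configuration (9S) in which the C2–C8 chain spans the face of the bicycle on which the C1–C2 bond lies. The step needs 6-endo over 5-exo attack, which the fully substituted C12 and the hindered tertiary radical should secure, and hydrogen-atom transfer to the 1,1-disubstituted alkene in preference to the trisubstituted C7=C8 alkene, which is why the second 1,1-disubstituted alkene of the target (C4=C20) is kept masked until step 14.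

Step 14
Reactants: 22 the tricyclic bis-silyl ether
Product: 24 6-O-deacetylcespitularin K (1R,6S,9S,7E), via hydroxysilane 23 (not isolated)
Conditions: HF·pyridine, pyridine, THF, 0 to 23 °C
Reagents that add atoms: none
Why: Fluoride/acid cleaves both silyl ethers, and the tertiary β-hydroxysilane undergoes acid-promoted Peterson elimination, which places the alkene only between C4 and C20 and removes the C4 stereocentre.

Step 15
Reactants: 24 6-O-deacetylcespitularin K
Product: 25 cespitularin K
Conditions: Ac2O, pyridine, CH2Cl2, 0 °C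
Reagents that add atoms: acetic anhydride, CC(=O)OC(C)=O
Why: Acetylation of the secondary allylic alcohol under mild conditions; the ring-C diketone should stay as the C–H diketo form, since its enol would be a cyclopentadienone.

**Compound list**
1 | (+)-limonene 1,2-oxide, (4R), cis/trans mixture | CC12OC1C[C@@H](CC2)C(C)=C | starting material
2 | (4R)-p-menth-8-ene-1,2-diol | CC1(O)C(O)C[C@@H](CC1)C(C)=C | intermediate
3 | (3R)-6-oxo-3-(prop-1-en-2-yl)heptanal | O=CC[C@@H](CCC(C)=O)C(C)=C | intermediate
4 | (5R)-7-hydroxy-5-(prop-1-en-2-yl)heptan-2-one | OCC[C@@H](CCC(C)=O)C(C)=C | intermediate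
5 | (5R)-7-iodo-5-(prop-1-en-2-yl)heptan-2-one | ICC[C@@H](CCC(C)=O)C(C)=C | intermediate
6 | 4-bromofuran-2(5H)-one | O=C1C=C(Br)CO1 | starting material
7 | alkylzinc iodide from 5 | I[Zn]CC[C@@H](CCC(C)=O)C(C)=C | intermediate
8 | 4-[(3S)-6-oxo-3-(prop-1-en-2-yl)heptyl]furan-2(5H)-one | O=C1OCC(CC[C@@H](CCC(C)=O)C(C)=C)=C1 | intermediate
9 | 1,1-dimethoxypropan-2-one (pyruvaldehyde dimethyl acetal) | CC(=O)C(OC)OC | starting material
10 | triethyl phosphonoacetate | CCOC(=O)CP(=O)(OCC)OCC | starting material
11 | ethyl (E)-4,4-dimethoxy-3-methylbut-2-enoate | CCOC(=O)/C=C(C)/C(OC)OC | intermediate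
12 | (E)-4,4-dimethoxy-3-methylbut-2-en-1-ol | OC/C=C(C)/C(OC)OC | intermediate
13 | (E)-4,4-dimethoxy-3-methylbut-2-enal | O=C/C=C(C)/C(OC)OC | intermediate
14 | diisopinocampheylboron enolate of 8 (enolised towards C5) | C=C(OB([C@H]1C[C@H]2C[C@@H]([C@@H]1C)C2(C)C)[C@H]1C[C@H]2C[C@@H]([C@@H]1C)C2(C)C)CC[C@H](CCC1=CC(=O)OC1)C(C)=C | intermediate
15 | 4-[(3S,8S,9E)-8-hydroxy-11,11-dimethoxy-10-methyl-6-oxo-3-(prop-1-en-2-yl)undec-9-en-1-yl]furan-2(5H)-one | O=C1OCC(CC[C@@H](CCC(=O)C[C@H](O)/C=C(C)/C(OC)OC)C(C)=C)=C1 | intermediate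
16 | 4-[(3S,8S,9E)-6,8-dihydroxy-11,11-dimethoxy-10-methyl-3-(prop-1-en-2-yl)-6-[(trimethylsilyl)methyl]undec-9-en-1-yl]furan-2(5H)-one, C4 epimers | O=C1OCC(CC[C@@H](CCC(O)(C[Si](C)(C)C)C[C@H](O)/C=C(C)/C(OC)OC)C(C)=C)=C1 | intermediate
17 | 2-(tert-butyldimethylsilyloxy)furan of 16 with C4 and C6 tert-butyldimethylsilyl ethers | CC(C)(C)[Si](C)(C)Oc1cc(CC[C@@H](CCC(O[Si](C)(C)C(C)(C)C)(C[Si](C)(C)C)C[C@H](O[Si](C)(C)C(C)(C)C)/C=C(C)/C(OC)OC)C(C)=C)co1 | intermediate
18 | 13-membered 9-methoxy butenolide (C9 and C18 epimers) | O=C1OC2C(OC)/C(C)=C/[C@@H](O[Si](C)(C)C(C)(C)C)CC(O[Si](C)(C)C(C)(C)C)(C[Si](C)(C)C)CC[C@H](CCC2=C1)C(C)=C | intermediate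
19 | 13-membered (Z)-ylidenebutenolide (C18=C9 Z, C7=C8 E, 6S, C1 from limonene) | O=C1O/C2=C\C(C)=C\[C@@H](O[Si](C)(C)C(C)(C)C)CC(O[Si](C)(C)C(C)(C)C)(C[Si](C)(C)C)CC[C@H](CCC2=C1)C(C)=C | intermediate
20 | 13-membered methyl (Z)-4-oxo-enoate (ring-opened keto ester) | COC(=O)/C=C1/CC[C@H](C(C)=C)CCC(O[Si](C)(C)C(C)(C)C)(C[Si](C)(C)C)C[C@H](O[Si](C)(C)C(C)(C)C)/C=C(C)/CC1=O | intermediate
21 | seco-A enedione (13-membered ring bridging C9 and C12 of the cyclopent-4-ene-1,3-dione; C9 epimers) | O=C1C=C2C(=O)C1/C(C)=C/[C@@H](O[Si](C)(C)C(C)(C)C)CC(O[Si](C)(C)C(C)(C)C)(C[Si](C)(C)C)CC[C@H](CC2)C(C)=C | intermediate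
22 | tricyclic bis-silyl ether (rings A, B, C; 6S, 9S; C4 epimers) | C[Si](C)(C)CC1(O[Si](C)(C)C(C)(C)C)CC[C@@H]2CCC3=C(C(=O)[C@H](C3=O)/C(C)=C/[C@@H](O[Si](C)(C)C(C)(C)C)C1)C2(C)C | intermediate
23 | tricyclic 4,6-diol with C4 CH2SiMe3 | C[Si](C)(C)CC1(O)CC[C@@H]2CCC3=C(C(=O)[C@H](C3=O)/C(C)=C/[C@@H](O)C1)C2(C)C | intermediate
24 | 6-O-deacetylcespitularin K | C=C1CC[C@@H]2CCC3=C(C(=O)[C@H](C3=O)/C(C)=C/[C@@H](O)C1)C2(C)C | intermediate
25 | cespitularin K | C=C1CC[C@@H]2CCC3=C(C(=O)[C@H](C3=O)/C(C)=C/[C@@H](OC(C)=O)C1)C2(C)C | target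

**Step count and risks**
Total step count: 15. Longest linear sequence: 12 steps (steps 1–4 and 8–15); steps 5–7 make the second fragment.

Steps most likely to fail:

1. Step 13 (Proposed new method). What may go wrong: protonolysis of the cobalt hydride by the acidic C9–H, or return of the hydrogen atom from C1 (isomerisation to the isopropylidene, which erases C1) faster than the 6-endo closure. The fallback sets out from 21 and closes the ring reductively. Fe(acac)3 and PhSiH3 in EtOH/ethylene glycol at 60 °C (hydrogen-atom-transfer Giese cyclisation) should give the saturated tricyclic 1,3-dione F1. Its dianion (LDA, 2.2 equiv, THF, −78 °C; second deprotonation at C12) is selenenylated with PhSeBr to the C12 phenylselenide F2. Oxidation with H2O2 (selenoxide syn-elimination towards C11 or C13, then Et3N) comes back to the route at 22.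

2. Step 11. What may go wrong: oligomerisation in place of ring closure, or attack on the oxocarbenium ion at its vinylogous position C7. The fallback closes the ring at C12–C13 by cross-coupling instead of at C9–C18; it sets out from iodide 5, enal 13 and bromofuranone 6. The same (+)-Ipc2BCl aldol reaction joins 5 and 13 to the iodo aldol F3; Me3SiCH2MgCl/CeCl3 gives the iodo diol F4, and t-BuMe2SiOTf/2,6-lutidine the bis-silyl ether F5. Bromofuranone 6 is converted (t-BuMe2SiOTf, Et3N) into the 4-bromo-2-silyloxyfuran F6, which is joined to the acetal of F5 (Me3SiOTf cat., −78 °C) to give the bromo methoxy adduct F7 (not isolated) and, with DBU, the bromo ylidenebutenolide F8. Zinc insertion into the primary iodide (Zn, LiCl, THF) gives the alkylzinc iodide F9 (not isolated), and Pd(OAc)2/SPhos at high dilution (intramolecular Negishi coupling with the vinylic bromide) comes back to the route at 19.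

3. Step 12. What may go wrong: conjugate addition of methoxide to the ylidenebutenolide, or β-elimination of the C6 silyloxy group from the extended enolate before the Dieckmann closure. The fallback replaces the acyl transfer by reduction, aldol closure and oxidation; it sets out from 19. i-Bu2AlH (1.1 equiv, CH2Cl2, −78 °C) reduces the enol lactone, and on work-up the (Z)-4-oxo-enal F10 is obtained. Et3N closes ring C by intramolecular aldol addition of C9 to the C10 aldehyde to give the 4-hydroxycyclopent-2-enone F11, and Dess–Martin periodinane oxidises it, which comes back to the route at 21.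

Further compounds
F1 | step 13 | saturated tricyclic 1,3-dione (C11 and C12 sp3; rest as 22) | C[Si](C)(C)CC1(O[Si](C)(C)C(C)(C)C)CC[C@@H]2CCC3C(C(=O)C(C3=O)/C(C)=C/[C@@H](O[Si](C)(C)C(C)(C)C)C1)C2(C)C
F2 | step 13 | C12 phenylselenide of F1 | C[Si](C)(C)CC1(O[Si](C)(C)C(C)(C)C)CC[C@@H]2CCC3([Se]c4ccccc4)C(C(=O)C(C3=O)/C(C)=C/[C@@H](O[Si](C)(C)C(C)(C)C)C1)C2(C)C
F3 | step 11 | iodo aldol from 5 and 13 (6S) | ICC[C@@H](CCC(=O)C[C@H](O)/C=C(C)/C(OC)OC)C(C)=C
F4 | step 11 | iodo diol with C4 CH2SiMe3 | ICC[C@@H](CCC(O)(C[Si](C)(C)C)C[C@H](O)/C=C(C)/C(OC)OC)C(C)=C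
F5 | step 11 | bis(tert-butyldimethylsilyl) ether of F4 | ICC[C@@H](CCC(O[Si](C)(C)C(C)(C)C)(C[Si](C)(C)C)C[C@H](O[Si](C)(C)C(C)(C)C)/C=C(C)/C(OC)OC)C(C)=C
F6 | step 11 | 4-bromo-2-(tert-butyldimethylsilyloxy)furan | CC(C)(C)[Si](C)(C)Oc1cc(Br)co1
F7 | step 11 | acyclic 4-bromo-5-(1-methoxyalkyl)butenolide | O=C1OC(C(OC)/C(C)=C/[C@@H](O[Si](C)(C)C(C)(C)C)CC(O[Si](C)(C)C(C)(C)C)(C[Si](C)(C)C)CC[C@H](CCI)C(C)=C)C(Br)=C1
F8 | step 11 | acyclic 4-bromo-(Z)-5-ylidenebutenolide with the iodoalkyl chain | O=C1O/C(=C\C(C)=C\[C@@H](O[Si](C)(C)C(C)(C)C)CC(O[Si](C)(C)C(C)(C)C)(C[Si](C)(C)C)CC[C@H](CCI)C(C)=C)C(Br)=C1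
F9 | step 11 | alkylzinc iodide from F8 | O=C1O/C(=C\C(C)=C\[C@@H](O[Si](C)(C)C(C)(C)C)CC(O[Si](C)(C)C(C)(C)C)(C[Si](C)(C)C)CC[C@H](CC[Zn]I)C(C)=C)C(Br)=C1
F10 | step 12 | 13-membered (Z)-4-oxo-enal | O=C/C=C1/CC[C@H](C(C)=C)CCC(O[Si](C)(C)C(C)(C)C)(C[Si](C)(C)C)C[C@H](O[Si](C)(C)C(C)(C)C)/C=C(C)/CC1=O
F11 | step 12 | 10-hydroxy analogue of 21 (4-hydroxycyclopent-2-enone) | OC1C=C2C(=O)C1/C(C)=C/[C@@H](O[Si](C)(C)C(C)(C)C)CC(O[Si](C)(C)C(C)(C)C)(C[Si](C)(C)C)CC[C@H](CC2)C(C)=C
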